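**Strategy.** The plan rests on opening the pyranone ring of the coumarin at C4–C4a and O1–C2. The benzo ring carries three oxygens (O1 on C8a, OH on C6, OH on C7) in the mutual positions found in hydroxyquinol. C2, C3 with its aryloxy group and C4 can therefore arrive together as an aryloxy formylacetate. One acid-mediated Pechmann annulation then forms both bonds, closes the pyranone ring and leaves the 6,7-diol free. Its precursor is the enol of ethyl 2-(4-bromo-2-methoxyphenoxy)-3-oxopropanoate. The bromine, para to the ether oxygen, later becomes the cinnamate carbon through a Heck coupling with the acrylate of protected (R)-danshensu, and one acidolysis completes the synthesis.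

Key step: step 3

Remark: (R)-danshensu is taken as the free acid; its commercial sodium salt would enter step 6 unchanged, because the carboxylate is the species that is alkylated.

**Step 1**
Reactants: 1 4-bromo-2-methoxyphenol; 2 ethyl bromoacetate
Product: 3 ethyl 2-(4-bromo-2-methoxyphenoxy)acetate
Conditions: K2CO3, acetone, reflux
Reagents that add atoms: none
Why: Williamson ether synthesis, in which the phenoxide formed by K2CO3 displaces bromide from the activated α-bromo ester by SN2.

**Step 2**
Reactants: 3 ethyl 2-(4-bromo-2-methoxyphenoxy)acetate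
Product: 5 ethyl (E)-2-(4-bromo-2-methoxyphenoxy)-3-hydroxyprop-2-enoate (enol of the formyl ester with OH cis to the ester carbonyl), via sodium enolate 4 (not isolated)
Conditions: NaH, HCO2Et (excess), THF, 0 °C → rt; then cold 1 M HCl; used crude
Reagents that add atoms: ethyl formate, CCOC=O
Why: Crossed Claisen condensation (C-formylation) of an aryloxyacetate with non-enolisable ethyl formate, driven by formation of the stabilised sodium enolate 4, which cold acid should convert into the hydrogen-bonded enol 5.

**Step 3**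
Reactants: 5 ethyl (E)-2-(4-bromo-2-methoxyphenoxy)-3-hydroxyprop-2-enoate; 6 benzene-1,2,4-triol
Product: 9 3-(4-bromo-2-methoxyphenoxy)-6,7-dihydroxy-2H-chromen-2-one, via benzylic carbinol 7 (not isolated), via trihydroxycinnamate 8 (not isolated)
Conditions: MeSO3H, 6 (1.2 equiv), N2, 0 °C → rt; poured onto ice
Reagents that add atoms: none
Why: Pechmann coumarin condensation in its formylacetate variant, the reaction type that turns hydroxyquinol into esculetin: the O-protonated aldehyde tautomer of 5 should be attacked by C5 of 6 to give carbinol 7, which ionises and loses the α-proton to give cinnamate 8. The 2-hydroxyl of the new aryl group (the former 4-OH of 6) then attacks the ester carbonyl held cis to it, a 6-exo-trig acyl substitution that closes the pyranone ring with loss of ethanol, while acid-catalysed E/Z equilibration of 8 feeds the cyclising isomer. No stereocentre is formed. Three selectivities are needed: attack at C5 of 6 rather than C3 or C6, secured because C5 is para to the 2-OH and ortho to the 4-OH and unhindered, whereas C3 is flanked by two hydroxyls and C6 is activated by one only; intermolecular capture rather than cyclodehydration onto the aryloxy ring to a benzofuran-2-carboxylate, secured because the only free ortho carbon of that ring is meta to both OMe and Br and far less nucleophilic than the triol; and elimination from 7 rather than capture by a second triol, secured by keeping 6 close to stoichiometric and by the acidic α-hydrogen, which lets the benzylic cation collapse to the conjugated ester. The aryl bromide, the methyl ether and the C3–O–aryl linkage should be inert to MeSO3H at room temperature, and the non-oxidising acid under nitrogen protects the air-sensitive triol.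

**Step 4**
Reactants: 9 3-(4-bromo-2-methoxyphenoxy)-6,7-dihydroxy-2H-chromen-2-one
Product: 10 3-(4-bromo-2-hydroxyphenoxy)-6,7-dihydroxy-2H-chromen-2-one
Conditions: BBr3 (5 equiv), CH2Cl2, −78 °C → rt; then ice-water
Reagents that add atoms: none
Why: Lewis-acid ether cleavage, in which BBr3 coordinates the methoxy oxygen and bromide removes the methyl group by SN2; the lactone, the aryl bromide and the C3–O–aryl ether, which offers no sp3 carbon for substitution, should survive.

**Step 5**
Reactants: 10 3-(4-bromo-2-hydroxyphenoxy)-6,7-dihydroxy-2H-chromen-2-one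
Product: 11 3-{4-bromo-2-[(4-methoxybenzyl)oxy]phenoxy}-6,7-bis[(4-methoxybenzyl)oxy]-2H-chromen-2-one
Conditions: 4-MeOC6H4CH2Cl (3.5 equiv), K2CO3, Bu4NI (cat.), DMF, 50 °C, N2
Reagents that add atoms: 4-methoxybenzyl chloride, COc1ccc(CCl)cc1
Why: Williamson O-benzylation of the three phenoxides under carbonate conditions that leave the coumarin lactone closed, which masks the catechol against oxidation and palladium chelation in the coupling step.

**Step 6**
Reactants: 12 (R)-danshensu, (2R)-3-(3,4-dihydroxyphenyl)-2-hydroxypropanoic acid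
Product: 13 4-methoxybenzyl (2R)-3-{3,4-bis[(4-methoxybenzyl)oxy]phenyl}-2-hydroxypropanoate
Conditions: 4-MeOC6H4CH2Cl (3.3 equiv), K2CO3, Bu4NI (cat.), DMF, rt, N2
Reagents that add atoms: 4-methoxybenzyl chloride, COc1ccc(CCl)cc1
Why: Carbonate-mediated alkylation of the carboxylate and the two phenoxides, while the secondary alcohol is not deprotonated by K2CO3 and stays free; no bond to the stereocentre is touched, so it remains R.

**Step 7**
Reactants: 13 4-methoxybenzyl (2R)-3-{3,4-bis[(4-methoxybenzyl)oxy]phenyl}-2-hydroxypropanoate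
Product: 14 4-methoxybenzyl (2R)-2-(acryloyloxy)-3-{3,4-bis[(4-methoxybenzyl)oxy]phenyl}propanoate
Conditions: CH2=CHCOCl, Et3N, CH2Cl2, −10 → 0 °C
Reagents that add atoms: acryloyl chloride, C=CC(=O)Cl
Why: O-acylation of the secondary alcohol by nucleophilic acyl substitution on the acid chloride, with the R configuration retained because the C–O bond of the stereocentre is not broken.

**Step 8**
Reactants: 11 3-{4-bromo-2-[(4-methoxybenzyl)oxy]phenoxy}-6,7-bis[(4-methoxybenzyl)oxy]-2H-chromen-2-one; 14 4-methoxybenzyl (2R)-2-(acryloyloxy)-3-{3,4-bis[(4-methoxybenzyl)oxy]phenyl}propanoate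
Product: 15 4-methoxybenzyl (2R)-3-{3,4-bis[(4-methoxybenzyl)oxy]phenyl}-2-{[(2E)-3-(4-{[6,7-bis((4-methoxybenzyl)oxy)-2-oxo-2H-chromen-3-yl]oxy}-3-[(4-methoxybenzyl)oxy]phenyl)prop-2-enoyl]oxy}propanoate
Conditions: Pd(OAc)2 (5 mol %), P(o-tol)3 (10 mol %), NaOAc, 14 (1.3 equiv), DMF, 110 °C, N2
Reagents that add atoms: none
Why: Mizoroki–Heck reaction, in which oxidative addition of the C–Br bond to zerovalent palladium (formed in the flask from Pd(OAc)2 and the phosphine), syn insertion of the acrylate with aryl delivered to the β-carbon and syn β-hydride elimination should give the E-cinnamate; the trisubstituted C3=C4 bond of the coumarin is too hindered to insert and the mild acetate base leaves the remote stereocentre alone.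

**Step 9**
Reactants: 15 the hexakis(4-methoxybenzyl)-protected coupling product
Product: 16 (2R)-3-(3,4-dihydroxyphenyl)-2-{[(2E)-3-{4-[(6,7-dihydroxy-2-oxo-2H-chromen-3-yl)oxy]-3-hydroxyphenyl}prop-2-enoyl]oxy}propanoic acid (target)
Conditions: TFA/CH2Cl2 (1:4), Et3SiH (12 equiv), 0 °C → rt
Reagents that add atoms: none
Why: SN1 acidolysis of the five 4-methoxybenzyl aryl ethers and the 4-methoxybenzyl ester, with the released benzylic cations reduced irreversibly by the silane so that they should not alkylate the catechol rings; the cinnamate ester, the lactone, the E-alkene and the R stereocentre are stable to TFA.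

**Compound list**
1 | 4-bromo-2-methoxyphenol | COc1cc(Br)ccc1O | starting material
2 | ethyl bromoacetate | CCOC(=O)CBr | starting material
3 | ethyl 2-(4-bromo-2-methoxyphenoxy)acetate | CCOC(=O)COc1ccc(Br)cc1OC | intermediate
4 | sodium (E)-2-(4-bromo-2-methoxyphenoxy)-3-ethoxy-3-oxoprop-1-en-1-olate (sodium enolate of the formyl ester) | [Na+].CCOC(=O)/C(Oc1ccc(Br)cc1OC)=C\[O-] | intermediate
5 | ethyl (E)-2-(4-bromo-2-methoxyphenoxy)-3-hydroxyprop-2-enoate (enol of ethyl 2-(4-bromo-2-methoxyphenoxy)-3-oxopropanoate) | CCOC(=O)/C(Oc1ccc(Br)cc1OC)=C\O | intermediate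
6 | benzene-1,2,4-triol (hydroxyquinol) | Oc1ccc(O)c(O)c1 | starting material
7 | ethyl 2-(4-bromo-2-methoxyphenoxy)-3-hydroxy-3-(2,4,5-trihydroxyphenyl)propanoate (mixture of diastereomers) | CCOC(=O)C(Oc1ccc(Br)cc1OC)C(O)c1cc(O)c(O)cc1O | intermediate
8 | ethyl (E)-2-(4-bromo-2-methoxyphenoxy)-3-(2,4,5-trihydroxyphenyl)prop-2-enoate (aryl cis to the ester) | CCOC(=O)/C(Oc1ccc(Br)cc1OC)=C\c1cc(O)c(O)cc1O | intermediate
9 | 3-(4-bromo-2-methoxyphenoxy)-6,7-dihydroxy-2H-chromen-2-one | COc1cc(Br)ccc1Oc1cc2cc(O)c(O)cc2oc1=O | intermediate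
10 | 3-(4-bromo-2-hydroxyphenoxy)-6,7-dihydroxy-2H-chromen-2-one | Oc1cc(Br)ccc1Oc1cc2cc(O)c(O)cc2oc1=O | intermediate
11 | 3-{4-bromo-2-[(4-methoxybenzyl)oxy]phenoxy}-6,7-bis[(4-methoxybenzyl)oxy]-2H-chromen-2-one | COc1ccc(COc2cc(Br)ccc2Oc2cc3cc(OCc4ccc(OC)cc4)c(OCc4ccc(OC)cc4)cc3oc2=O)cc1 | intermediate
12 | (R)-danshensu, (2R)-3-(3,4-dihydroxyphenyl)-2-hydroxypropanoic acid | O[C@H](Cc1ccc(O)c(O)c1)C(=O)O | starting material
13 | 4-methoxybenzyl (2R)-3-{3,4-bis[(4-methoxybenzyl)oxy]phenyl}-2-hydroxypropanoate | O[C@H](Cc1ccc(OCc2ccc(OC)cc2)c(OCc2ccc(OC)cc2)c1)C(=O)OCc1ccc(OC)cc1 | intermediate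
14 | 4-methoxybenzyl (2R)-2-(acryloyloxy)-3-{3,4-bis[(4-methoxybenzyl)oxy]phenyl}propanoate | C=CC(=O)O[C@H](Cc1ccc(OCc2ccc(OC)cc2)c(OCc2ccc(OC)cc2)c1)C(=O)OCc1ccc(OC)cc1 | intermediate
15 | 4-methoxybenzyl (2R)-3-{3,4-bis[(4-methoxybenzyl)oxy]phenyl}-2-{[(2E)-3-(4-{[6,7-bis((4-methoxybenzyl)oxy)-2-oxo-2H-chromen-3-yl]oxy}-3-[(4-methoxybenzyl)oxy]phenyl)prop-2-enoyl]oxy}propanoate | O=C(/C=C/c1ccc(Oc2cc3cc(OCc4ccc(OC)cc4)c(OCc4ccc(OC)cc4)cc3oc2=O)c(OCc2ccc(OC)cc2)c1)O[C@H](Cc1ccc(OCc2ccc(OC)cc2)c(OCc2ccc(OC)cc2)c1)C(=O)OCc1ccc(OC)cc1 | intermediate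
16 | (2R)-3-(3,4-dihydroxyphenyl)-2-{[(2E)-3-{4-[(6,7-dihydroxy-2-oxo-2H-chromen-3-yl)oxy]-3-hydroxyphenyl}prop-2-enoyl]oxy}propanoic acid | O=C(/C=C/c1ccc(Oc2cc3cc(O)c(O)cc3oc2=O)c(O)c1)O[C@H](Cc1ccc(O)c(O)c1)C(=O)O | target

**Step count.** Total: 9 steps. Longest linear sequence: 7 steps (steps 1, 2, 3, 4, 5, 8, 9); the danshensu branch (steps 6, 7) joins at step 8.

**Steps most likely to fail**

Step 3. The bimolecular hydroxyalkylation may lose to cyclodehydration of 5 onto its own aryloxy ring, to a second arylation of the benzylic carbinol, or to degradation of the triol in acid. The fallback fixes the regiochemistry in an aldehyde partner and closes the pyranone ring by a Perkin-type condensation. It sets out from ester 3: saponification (LiOH, THF/H2O, then HCl) would give (4-bromo-2-methoxyphenoxy)acetic acid F1. Heating this acid with commercial 2-hydroxy-4,5-dimethoxybenzaldehyde in Ac2O/Et3N at 120 °C (O-acylation, intramolecular aldol-type condensation, dehydration) would give 3-(4-bromo-2-methoxyphenoxy)-6,7-dimethoxy-2H-chromen-2-one F2. Excess BBr3 in CH2Cl2 would then remove all three methyl groups, and the route is rejoined at triol 10.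

Step 8. Oxidative addition into the electron-rich C–Br bond may be too slow at temperatures the acrylate tolerates, so that thermal oligomerisation of 14 or slow base-induced erosion of the stereocentre takes over. The fallback forms the alkene by cross-metathesis. It sets out from bromide 11: Stille vinylation (Bu3SnCH=CH2, Pd(PPh3)4, toluene, 100 °C) would give 3-{4-ethenyl-2-[(4-methoxybenzyl)oxy]phenoxy}-6,7-bis[(4-methoxybenzyl)oxy]-2H-chromen-2-one F3. Cross-metathesis of this styrene with acrylate 14 (second-generation Hoveyda–Grubbs catalyst, CH2Cl2, 40 °C) should give the E-cinnamate with loss of ethene, rejoining the route at 15.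

Step 9. The six benzylic cations released by acidolysis may re-attach to the electron-rich catechol rings (Friedel–Crafts C-benzylation) faster than the silane intercepts them, or cleavage may stall at partly protected material. The fallback exchanges the protecting groups for methoxymethyl acetals, whose fragments are taken up by the aqueous medium. It sets out from triol 10 and (R)-danshensu 12. MOMCl/i-Pr2NEt in CH2Cl2 on 10 would give 3-[4-bromo-2-(methoxymethoxy)phenoxy]-6,7-bis(methoxymethoxy)-2H-chromen-2-one F4. MOMCl/K2CO3 in acetone on 12 would give methoxymethyl (2R)-3-[3,4-bis(methoxymethoxy)phenyl]-2-hydroxypropanoate F5, with the secondary alcohol left free. Acryloylation as in step 7 would give methoxymethyl (2R)-2-(acryloyloxy)-3-[3,4-bis(methoxymethoxy)phenyl]propanoate F6. Heck coupling of the bromide with this acrylate as in step 8 would give the hexakis(methoxymethyl)-protected coupling product F7. Aqueous 3 M HCl in THF at 40 °C would hydrolyse the five aryl acetals and the acylal-type ester, rejoining the route at target 16.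

**Further compounds**
F1 | step 3 | (4-bromo-2-methoxyphenoxy)acetic acid | COc1cc(Br)ccc1OCC(=O)O
F2 | step 3 | 3-(4-bromo-2-methoxyphenoxy)-6,7-dimethoxy-2H-chromen-2-one | COc1cc(Br)ccc1Oc1cc2cc(OC)c(OC)cc2oc1=O
F3 | step 8 | 3-{4-ethenyl-2-[(4-methoxybenzyl)oxy]phenoxy}-6,7-bis[(4-methoxybenzyl)oxy]-2H-chromen-2-one | C=Cc1ccc(Oc2cc3cc(OCc4ccc(OC)cc4)c(OCc4ccc(OC)cc4)cc3oc2=O)c(OCc2ccc(OC)cc2)c1
F4 | step 9 | 3-[4-bromo-2-(methoxymethoxy)phenoxy]-6,7-bis(methoxymethoxy)-2H-chromen-2-one | COCOc1cc(Br)ccc1Oc1cc2cc(OCOC)c(OCOC)cc2oc1=O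
F5 | step 9 | methoxymethyl (2R)-3-[3,4-bis(methoxymethoxy)phenyl]-2-hydroxypropanoate | O[C@H](Cc1ccc(OCOC)c(OCOC)c1)C(=O)OCOC
F6 | step 9 | methoxymethyl (2R)-2-(acryloyloxy)-3-[3,4-bis(methoxymethoxy)phenyl]propanoate | C=CC(=O)O[C@H](Cc1ccc(OCOC)c(OCOC)c1)C(=O)OCOC
F7 | step 9 | methoxymethyl (2R)-3-[3,4-bis(methoxymethoxy)phenyl]-2-{[(2E)-3-(4-{[6,7-bis(methoxymethoxy)-2-oxo-2H-chromen-3-yl]oxy}-3-(methoxymethoxy)phenyl)prop-2-enoyl]oxy}propanoate | O=C(/C=C/c1ccc(Oc2cc3cc(OCOC)c(OCOC)cc3oc2=O)c(OCOC)c1)O[C@H](Cc1ccc(OCOC)c(OCOC)c1)C(=O)OCOC
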